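**Retrosynthetic overview**
1. Target 17 comes from 16 by removing four silyl groups. 16 comes from diazoketone 15 by closing ring C last, through the C2–C3 bond, in a carbenoid C–H insertion that also creates the only stereocentre.
2. Enabling feature: C2 is bonded to O1 and is benzylic to the electron-rich catechol ring B, so in the opened form it is the CH2 of an aryl benzyl ether with hydridic C–H bonds. C3 lies α to the C4 ketone and can be made a carbenoid from a diazoketone. Both arms sit on the adjacent ring-A carbons C8a and C4a, so the six-membered ring C (O1, C2, C3, C4, C4a, C8a) results.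
3. 15 comes from methyl ketone 13 by diazo transfer. The (Z)-side chain of 13 comes from arylacetaldehyde 9 (Still–Gennari olefination, reduction), and 9 from allyl arene 8.
4. 8 comes from phenol 4 and benzylic alcohol 7 (Mitsunobu). The allyl group is placed on C8 by Claisen rearrangement of a mono-allyl ether of 1, which also distinguishes the two phenol oxygens.
5. Rings A and B are bought (1 and 5); ring C is the only ring formed.

Key step: step 13

Abbreviations: TBS = tert-butyldimethylsilyl, TIPS = triisopropylsilyl. Flavanone numbering (O1, C2, C3, C4, C4a, C5–C8, C8a) is used throughout.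

The enantiomer of the catalyst Rh2(PTTL)4 that selects the pro-S benzylic hydrogen and so gives the (2S)-flavanone is fixed in a first screen, and the route is written for it.

**Step 1**
Reactants: 1 2',6'-dihydroxy-4'-methoxyacetophenone
Product: 2 1-[2-(allyloxy)-6-hydroxy-4-methoxyphenyl]ethan-1-one
Conditions: allyl bromide (1.05 equiv), K2CO3, acetone, reflux
Reagents that add atoms: allyl bromide, C=CCBr
Why: Williamson etherification of the symmetrical diphenol should stop at the mono-ether, because the remaining hydroxyl is held in a hydrogen bond to the acetyl group and is much less nucleophilic.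

**Step 2**
Reactants: 2 1-[2-(allyloxy)-6-hydroxy-4-methoxyphenyl]ethan-1-one
Product: 3 1-[2-(allyloxy)-4-methoxy-6-(triisopropylsilyloxy)phenyl]ethan-1-one
Conditions: TIPSOTf, 2,6-lutidine, CH2Cl2, 0 °C to rt
Reagents that add atoms: triisopropylsilyl trifluoromethanesulfonate, CC(C)[Si](OS(=O)(=O)C(F)(F)F)(C(C)C)C(C)C
Why: Silylation of the hydrogen-bonded phenol with a silyl triflate and a hindered base caps the future O5 with a group that has no C–H next to oxygen (nothing for the later carbenoid to attack) and is too bulky to migrate.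

**Step 3**
Reactants: 3 1-[2-(allyloxy)-4-methoxy-6-(triisopropylsilyloxy)phenyl]ethan-1-one
Product: 4 1-[3-allyl-2-hydroxy-4-methoxy-6-(triisopropylsilyloxy)phenyl]ethan-1-one
Conditions: N,N-diethylaniline, 190 °C, sealed tube
Reagents that add atoms: none
Why: The aromatic Claisen rearrangement ([3,3]-sigmatropic shift, then tautomerisation) can deliver the allyl group only to the single free ortho carbon, the future C8, and at the same time frees the phenol that becomes O1.

**Step 4**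
Reactants: 5 3,4-dihydroxybenzaldehyde
Product: 6 3,4-bis(tert-butyldimethylsilyloxy)benzaldehyde
Conditions: TBSCl (2.3 equiv), imidazole, DMF, rt
Reagents that add atoms: tert-butyldimethylsilyl chloride, CC(C)(C)[Si](C)(C)Cl
Why: Standard imidazole-mediated silylation of both catechol hydroxyls.

**Step 5**
Reactants: 6 3,4-bis(tert-butyldimethylsilyloxy)benzaldehyde
Product: 7 [3,4-bis(tert-butyldimethylsilyloxy)phenyl]methanol
Conditions: NaBH4, THF/MeOH, 0 °C
Reagents that add atoms: none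
Why: Borohydride reduction of the aldehyde, under which aryl silyl ethers should survive at 0 °C.

**Step 6**
Reactants: 4 1-[3-allyl-2-hydroxy-4-methoxy-6-(triisopropylsilyloxy)phenyl]ethan-1-one; 7 [3,4-bis(tert-butyldimethylsilyloxy)phenyl]methanol
Product: 8 1-[3-allyl-2-{[3,4-bis(TBSO)phenyl]methoxy}-4-methoxy-6-(TIPSO)phenyl]ethan-1-one
Conditions: PPh3, DIAD, THF, 0 °C to rt
Reagents that add atoms: none
Why: Mitsunobu etherification joins the primary benzylic alcohol to the phenol (acidified by the ortho acetyl group) under neutral conditions that spare all three aryl silyl ethers.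

**Step 7**
Reactants: 8 1-[3-allyl-2-{[3,4-bis(TBSO)phenyl]methoxy}-4-methoxy-6-(TIPSO)phenyl]ethan-1-one
Product: 9 2-[3-acetyl-2-{[3,4-bis(TBSO)phenyl]methoxy}-6-methoxy-4-(TIPSO)phenyl]acetaldehyde
Conditions: OsO4 (2 mol %), NaIO4, 2,6-lutidine, dioxane/H2O 3:1, rt
Reagents that add atoms: osmium tetroxide (catalytic oxygen carrier), O=[Os](=O)(=O)=O; sodium periodate (terminal oxidant, source of the aldehyde oxygen), [Na+].[O-]I(=O)(=O)=O
Why: Lemieux–Johnson cleavage (dihydroxylation, then glycol cleavage) of the only alkene gives the arylacetaldehyde, which cannot lactolise because both ortho oxygens are capped.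

**Step 8**
Reactants: 9 2-[3-acetyl-2-{[3,4-bis(TBSO)phenyl]methoxy}-6-methoxy-4-(TIPSO)phenyl]acetaldehyde
Product: 10 ethyl (2Z)-4-[3-acetyl-2-{[3,4-bis(TBSO)phenyl]methoxy}-6-methoxy-4-(TIPSO)phenyl]-2-methylbut-2-enoate
Conditions: ethyl 2-[bis(2,2,2-trifluoroethoxy)phosphoryl]propanoate, KN(SiMe3)2, 18-crown-6, THF, −78 °C
Reagents that add atoms: ethyl 2-[bis(2,2,2-trifluoroethoxy)phosphoryl]propanoate, CCOC(=O)C(C)P(=O)(OCC(F)(F)F)OCC(F)(F)F
Why: Still–Gennari olefination (electron-poor phosphonate, dissociated potassium counter-ion, fast irreversible elimination) should give the (Z)-trisubstituted enoate with the ester cis to the ArCH2 group, the aldehyde reacting in preference to the hindered methyl ketone.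

**Step 9**
Reactants: 10 ethyl (2Z)-4-[3-acetyl-2-{[3,4-bis(TBSO)phenyl]methoxy}-6-methoxy-4-(TIPSO)phenyl]-2-methylbut-2-enoate
Product: 11 (2Z)-4-[2-{[3,4-bis(TBSO)phenyl]methoxy}-3-(1-hydroxyethyl)-6-methoxy-4-(TIPSO)phenyl]-2-methylbut-2-en-1-ol (racemic at the carbinol carbon)
Conditions: iBu2AlH (5 equiv), CH2Cl2, −78 °C; aq. potassium sodium tartrate
Reagents that add atoms: none
Why: Hydride 1,2-reduction of the enoate gives the (Z)-allylic alcohol with the geometry intact; the aryl ketone is knowingly reduced as well (restored in step 11), and the bulky TIPS group should not migrate to the new alkoxide.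

**Step 10**
Reactants: 11 (2Z)-4-[2-{[3,4-bis(TBSO)phenyl]methoxy}-3-(1-hydroxyethyl)-6-methoxy-4-(TIPSO)phenyl]-2-methylbut-2-en-1-ol
Product: 12 1-[2-{[3,4-bis(TBSO)phenyl]methoxy}-3-[(2Z)-4-(TBSO)-3-methylbut-2-en-1-yl]-4-methoxy-6-(TIPSO)phenyl]ethan-1-ol (racemic)
Conditions: TBSCl (1.1 equiv), imidazole, CH2Cl2, 0 °C
Reagents that add atoms: tert-butyldimethylsilyl chloride, CC(C)(C)[Si](C)(C)Cl
Why: Selective silylation of the primary allylic alcohol, the secondary benzylic alcohol being shielded by two ortho substituents.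

**Step 11**
Reactants: 12 1-[2-{[3,4-bis(TBSO)phenyl]methoxy}-3-[(2Z)-4-(TBSO)-3-methylbut-2-en-1-yl]-4-methoxy-6-(TIPSO)phenyl]ethan-1-ol
Product: 13 1-[2-{[3,4-bis(TBSO)phenyl]methoxy}-3-[(2Z)-4-(TBSO)-3-methylbut-2-en-1-yl]-4-methoxy-6-(TIPSO)phenyl]ethan-1-one
Conditions: Dess–Martin periodinane, pyridine, CH2Cl2, 0 °C to rt
Reagents that add atoms: none
Why: Dess–Martin oxidation returns the methyl ketone under near-neutral conditions that leave silyl ethers, the electron-rich benzyl ether and the alkene untouched.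

**Step 12**
Reactants: 13 1-[2-{[3,4-bis(TBSO)phenyl]methoxy}-3-[(2Z)-4-(TBSO)-3-methylbut-2-en-1-yl]-4-methoxy-6-(TIPSO)phenyl]ethan-1-one
Product: 15 2-diazo-1-[2-{[3,4-bis(TBSO)phenyl]methoxy}-3-[(2Z)-4-(TBSO)-3-methylbut-2-en-1-yl]-4-methoxy-6-(TIPSO)phenyl]ethan-1-one, via trifluoroacetyl diketone 14 (not isolated)
Conditions: LiN(SiMe3)2, THF, −78 °C; CF3CO2CH2CF3; aq. HCl work-up, crude 14 taken on; MsN3, Et3N, H2O (1 equiv), MeCN, rt
Reagents that add atoms: methanesulfonyl azide (the N2 unit of 15), CS(=O)(=O)N=[N+]=[N-]; 2,2,2-trifluoroethyl trifluoroacetate (the trifluoroacetyl group of 14 only), O=C(OCC(F)(F)F)C(F)(F)F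
Why: Detrifluoroacetylative diazo transfer (Danheiser variant of the Regitz reaction): the kinetic enolate of the only enolisable ketone is trifluoroacetylated, and the activated diketone takes up the diazo group with loss of the trifluoroacetyl unit.

**Step 13**
Reactants: 15 2-diazo-1-[2-{[3,4-bis(TBSO)phenyl]methoxy}-3-[(2Z)-4-(TBSO)-3-methylbut-2-en-1-yl]-4-methoxy-6-(TIPSO)phenyl]ethan-1-one
Product: 16 (2S)-2-[3,4-bis(TBSO)phenyl]-8-[(2Z)-4-(TBSO)-3-methylbut-2-en-1-yl]-7-methoxy-5-(TIPSO)-2,3-dihydro-4H-chromen-4-one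
Conditions: Rh2(PTTL)4, dirhodium tetrakis[N-phthaloyl-tert-leucinate] (2 mol %, antipode that gives the (2S) product), CH2Cl2, 0 °C, slow addition of 15 at high dilution
Reagents that add atoms: none
Why: Rh2(PTTL)4 expels N2 from 15 to give an electrophilic rhodium carbenoid at C3, which inserts through a concerted, asynchronous, hydride-transfer-like three-centre transition state into one of the two enantiotopic C–H bonds of the O1–CH2–aryl group, forming the C2–C3 bond and releasing the catalyst. The closest known reaction type is the dirhodium-tetracarboxylate-catalysed intramolecular C–H insertion of 2-alkoxyphenyl α-diazoketones next to the ether oxygen, which gives chroman-4-ones, together with carbenoid insertions into benzylic ether C–H bonds under phthalimido-amino-acid rhodium carboxylates. Ring C (O1, C2, C3, C4, C4a, C8a) is closed as a 1,6-C–H insertion through a six-membered chair-like transition state with the ring-B aryl group equatorial. C2 is the only new stereocentre: the chiral carboxylate pocket selects the pro-S benzylic hydrogen, and since insertion proceeds with retention this gives (2S); the substrate has no stereocentre to match or mismatch. Insertion must win over attack of the carbenoid on the O1 lone pair (oxonium ylide, then 1,2-benzyl shift to a benzofuranone), over addition to ring B or the side-chain alkene, and over dimerisation. The substrate secures this because the C2–H bonds are doubly activated (α to O1 and benzylic to the bis-silyloxyphenyl ring), O1 is a weakly nucleophilic aryl ether oxygen flanked by two ortho substituents, the silyl ether at O5 offers no C–H next to oxygen, the C8 side chain is meta to the carbenoid arm and cannot reach it, and slow addition at high dilution suppresses bimolecular paths.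

**Step 14**
Reactants: 16 (2S)-2-[3,4-bis(TBSO)phenyl]-8-[(2Z)-4-(TBSO)-3-methylbut-2-en-1-yl]-7-methoxy-5-(TIPSO)-2,3-dihydro-4H-chromen-4-one
Product: 17 (2S)-2-(3,4-dihydroxyphenyl)-5-hydroxy-8-[(2Z)-4-hydroxy-3-methylbut-2-en-1-yl]-7-methoxy-2,3-dihydro-4H-chromen-4-one (target)
Conditions: TBAF/AcOH (1:1, 6 equiv), THF, 0 °C to rt
Reagents that add atoms: none
Why: Fluoride desilylation of the three aryl silyl ethers and the primary allylic silyl ether, buffered with acetic acid so that the phenols stay protonated and the flavanone cannot open by retro-oxa-Michael reaction, which should preserve C2.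

**Compound list**
1 | 2',6'-dihydroxy-4'-methoxyacetophenone | CC(=O)c1c(O)cc(OC)cc1O | starting material
2 | 1-[2-(allyloxy)-6-hydroxy-4-methoxyphenyl]ethan-1-one | CC(=O)c1c(OCC=C)cc(OC)cc1O | intermediate
3 | 1-[2-(allyloxy)-4-methoxy-6-(triisopropylsilyloxy)phenyl]ethan-1-one | CC(=O)c1c(OCC=C)cc(OC)cc1O[Si](C(C)C)(C(C)C)C(C)C | intermediate
4 | 1-[3-allyl-2-hydroxy-4-methoxy-6-(triisopropylsilyloxy)phenyl]ethan-1-one | CC(=O)c1c(O)c(CC=C)c(OC)cc1O[Si](C(C)C)(C(C)C)C(C)C | intermediate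
5 | 3,4-dihydroxybenzaldehyde | O=Cc1ccc(O)c(O)c1 | starting material
6 | 3,4-bis(tert-butyldimethylsilyloxy)benzaldehyde | O=Cc1ccc(O[Si](C)(C)C(C)(C)C)c(O[Si](C)(C)C(C)(C)C)c1 | intermediate
7 | [3,4-bis(tert-butyldimethylsilyloxy)phenyl]methanol | OCc1ccc(O[Si](C)(C)C(C)(C)C)c(O[Si](C)(C)C(C)(C)C)c1 | intermediate
8 | 1-[3-allyl-2-{[3,4-bis(TBSO)phenyl]methoxy}-4-methoxy-6-(TIPSO)phenyl]ethan-1-one | CC(=O)c1c(OCc2ccc(O[Si](C)(C)C(C)(C)C)c(O[Si](C)(C)C(C)(C)C)c2)c(CC=C)c(OC)cc1O[Si](C(C)C)(C(C)C)C(C)C | intermediate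
9 | 2-[3-acetyl-2-{[3,4-bis(TBSO)phenyl]methoxy}-6-methoxy-4-(TIPSO)phenyl]acetaldehyde | CC(=O)c1c(OCc2ccc(O[Si](C)(C)C(C)(C)C)c(O[Si](C)(C)C(C)(C)C)c2)c(CC=O)c(OC)cc1O[Si](C(C)C)(C(C)C)C(C)C | intermediate
10 | ethyl (2Z)-4-[3-acetyl-2-{[3,4-bis(TBSO)phenyl]methoxy}-6-methoxy-4-(TIPSO)phenyl]-2-methylbut-2-enoate | CCOC(=O)/C(C)=C\Cc1c(OC)cc(O[Si](C(C)C)(C(C)C)C(C)C)c(C(C)=O)c1OCc1ccc(O[Si](C)(C)C(C)(C)C)c(O[Si](C)(C)C(C)(C)C)c1 | intermediate
11 | (2Z)-4-[2-{[3,4-bis(TBSO)phenyl]methoxy}-3-(1-hydroxyethyl)-6-methoxy-4-(TIPSO)phenyl]-2-methylbut-2-en-1-ol, racemic carbinol | CC(O)c1c(OCc2ccc(O[Si](C)(C)C(C)(C)C)c(O[Si](C)(C)C(C)(C)C)c2)c(C/C=C(/C)CO)c(OC)cc1O[Si](C(C)C)(C(C)C)C(C)C | intermediate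
12 | 1-[2-{[3,4-bis(TBSO)phenyl]methoxy}-3-[(2Z)-4-(TBSO)-3-methylbut-2-en-1-yl]-4-methoxy-6-(TIPSO)phenyl]ethan-1-ol, racemic | CC(O)c1c(OCc2ccc(O[Si](C)(C)C(C)(C)C)c(O[Si](C)(C)C(C)(C)C)c2)c(C/C=C(/C)CO[Si](C)(C)C(C)(C)C)c(OC)cc1O[Si](C(C)C)(C(C)C)C(C)C | intermediate
13 | 1-[2-{[3,4-bis(TBSO)phenyl]methoxy}-3-[(2Z)-4-(TBSO)-3-methylbut-2-en-1-yl]-4-methoxy-6-(TIPSO)phenyl]ethan-1-one | CC(=O)c1c(OCc2ccc(O[Si](C)(C)C(C)(C)C)c(O[Si](C)(C)C(C)(C)C)c2)c(C/C=C(/C)CO[Si](C)(C)C(C)(C)C)c(OC)cc1O[Si](C(C)C)(C(C)C)C(C)C | intermediate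
14 | 1-[2-{[3,4-bis(TBSO)phenyl]methoxy}-3-[(2Z)-4-(TBSO)-3-methylbut-2-en-1-yl]-4-methoxy-6-(TIPSO)phenyl]-4,4,4-trifluorobutane-1,3-dione (not isolated) | O=C(CC(=O)C(F)(F)F)c1c(OCc2ccc(O[Si](C)(C)C(C)(C)C)c(O[Si](C)(C)C(C)(C)C)c2)c(C/C=C(/C)CO[Si](C)(C)C(C)(C)C)c(OC)cc1O[Si](C(C)C)(C(C)C)C(C)C | intermediate
15 | 2-diazo-1-[2-{[3,4-bis(TBSO)phenyl]methoxy}-3-[(2Z)-4-(TBSO)-3-methylbut-2-en-1-yl]-4-methoxy-6-(TIPSO)phenyl]ethan-1-one | [N-]=[N+]=CC(=O)c1c(OCc2ccc(O[Si](C)(C)C(C)(C)C)c(O[Si](C)(C)C(C)(C)C)c2)c(C/C=C(/C)CO[Si](C)(C)C(C)(C)C)c(OC)cc1O[Si](C(C)C)(C(C)C)C(C)C | intermediate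
16 | (2S)-2-[3,4-bis(TBSO)phenyl]-8-[(2Z)-4-(TBSO)-3-methylbut-2-en-1-yl]-7-methoxy-5-(TIPSO)-2,3-dihydro-4H-chromen-4-one | COc1cc(O[Si](C(C)C)(C(C)C)C(C)C)c2c(c1C/C=C(/C)CO[Si](C)(C)C(C)(C)C)O[C@H](c1ccc(O[Si](C)(C)C(C)(C)C)c(O[Si](C)(C)C(C)(C)C)c1)CC2=O | intermediate
17 | (2S)-2-(3,4-dihydroxyphenyl)-5-hydroxy-8-[(2Z)-4-hydroxy-3-methylbut-2-en-1-yl]-7-methoxy-2,3-dihydro-4H-chromen-4-one | COc1cc(O)c2c(c1C/C=C(/C)CO)O[C@H](c1ccc(O)c(O)c1)CC2=O | target

**Step count and risks**
Total steps: 14. Longest linear sequence: 12 (steps 1–3 and 6–14).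

Steps most likely to fail:

1. Step 13. The chiral carboxylate may discriminate the two enantiotopic benzylic C–H bonds incompletely, and the catalyst that best suppresses capture of the carbenoid by the O1 lone pair (ylide formation, 1,2-benzyl shift) may not be a highly enantioselective one. The fallback separates the two tasks and sets out from 15. Ring closure with achiral Rh2(esp)2, dirhodium bis(α,α,α',α'-tetramethyl-1,3-benzenedipropanoate), chosen for chemoselectivity alone (CH2Cl2, rt), would give the racemic silylated flavanone F1. Kinetic resolution of F1 by asymmetric transfer hydrogenation, a method established for flavanones (RhCl[TsDPEN](C5Me5), HCO2H/Et3N, EtOAc, rt, to about half conversion, with the TsDPEN antipode that reduces the (2R)-ketone faster), would convert the unwanted antipode into the (2R,4R)-cis-flavan-4-ol F2. The unreduced (2S)-ketone is 16, where the route is rejoined.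

2. Step 8. Z-selectivity may erode, or the base may enolise and self-condense the arylacetaldehyde. The fallback fixes the geometry by stereospecific cross-coupling and sets out from 9. Ramirez olefination (CBr4, PPh3, CH2Cl2, 0 °C) would give the 1,1-dibromoalkene F3. Trans-selective Negishi monomethylation (Me2Zn, PdCl2(DPEphos) cat., THF, rt) replaces the bromine trans to the ArCH2 group and would give the (Z)-bromoalkene F4. Stille coupling with (tributylstannyl)methanol (Pd(PPh3)4, dioxane, 90 °C), which proceeds with retention, would give the (Z)-allylic alcohol F5 with the aryl ketone untouched. Silylation (TBSCl, imidazole) then gives 13, where the route is rejoined; steps 9–11 are not needed in this variant.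

3. Step 6. The redox condensation may be slow at the hydrogen-bonded, di-ortho-substituted phenol, so that alkylation of the reduced azodicarboxylate takes over. The fallback is a Williamson etherification and sets out from 7 and 4. Appel bromination of 7 (CBr4, PPh3, CH2Cl2, 0 °C) would give 4-(bromomethyl)-1,2-bis(tert-butyldimethylsilyloxy)benzene F6. Alkylation of 4 with F6 (K2CO3, acetone, rt, short reaction time to spare the aryl silyl ethers) then gives 8, where the route is rejoined.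

**Further compounds**
F1 | step 13 | racemic 2-[3,4-bis(TBSO)phenyl]-8-[(2Z)-4-(TBSO)-3-methylbut-2-en-1-yl]-7-methoxy-5-(TIPSO)-2,3-dihydro-4H-chromen-4-one | COc1cc(O[Si](C(C)C)(C(C)C)C(C)C)c2c(c1C/C=C(/C)CO[Si](C)(C)C(C)(C)C)OC(c1ccc(O[Si](C)(C)C(C)(C)C)c(O[Si](C)(C)C(C)(C)C)c1)CC2=O
F2 | step 13 | (2R,4R)-2-[3,4-bis(TBSO)phenyl]-8-[(2Z)-4-(TBSO)-3-methylbut-2-en-1-yl]-7-methoxy-5-(TIPSO)-3,4-dihydro-2H-chromen-4-ol (cis) | COc1cc(O[Si](C(C)C)(C(C)C)C(C)C)c2c(c1C/C=C(/C)CO[Si](C)(C)C(C)(C)C)O[C@@H](c1ccc(O[Si](C)(C)C(C)(C)C)c(O[Si](C)(C)C(C)(C)C)c1)C[C@H]2O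
F3 | step 8 | 1-[2-{[3,4-bis(TBSO)phenyl]methoxy}-3-(3,3-dibromoprop-2-en-1-yl)-4-methoxy-6-(TIPSO)phenyl]ethan-1-one | CC(=O)c1c(OCc2ccc(O[Si](C)(C)C(C)(C)C)c(O[Si](C)(C)C(C)(C)C)c2)c(CC=C(Br)Br)c(OC)cc1O[Si](C(C)C)(C(C)C)C(C)C
F4 | step 8 | 1-[2-{[3,4-bis(TBSO)phenyl]methoxy}-3-[(2Z)-3-bromobut-2-en-1-yl]-4-methoxy-6-(TIPSO)phenyl]ethan-1-one | CC(=O)c1c(OCc2ccc(O[Si](C)(C)C(C)(C)C)c(O[Si](C)(C)C(C)(C)C)c2)c(C/C=C(/C)Br)c(OC)cc1O[Si](C(C)C)(C(C)C)C(C)C
F5 | step 8 | 1-[2-{[3,4-bis(TBSO)phenyl]methoxy}-3-[(2Z)-4-hydroxy-3-methylbut-2-en-1-yl]-4-methoxy-6-(TIPSO)phenyl]ethan-1-one | CC(=O)c1c(OCc2ccc(O[Si](C)(C)C(C)(C)C)c(O[Si](C)(C)C(C)(C)C)c2)c(C/C=C(/C)CO)c(OC)cc1O[Si](C(C)C)(C(C)C)C(C)C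
F6 | step 6 | 4-(bromomethyl)-1,2-bis(tert-butyldimethylsilyloxy)benzene | BrCc1ccc(O[Si](C)(C)C(C)(C)C)c(O[Si](C)(C)C(C)(C)C)c1
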